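**Plan**

1. Late cuts: the O6 acetyl group, the enyne carbons C1–C3 (back to a C4 aldehyde, carried as a silyl ether) and C12–Br (back to the C12 carbinol of opposite configuration); the C14–C15 ethyl group is traced back to a vinyl group.
2. Core cut: C12–C13 of the oxocene (O–C7–C8–C9=C10–C11–C12–C13). The C12 carbinol sits next to ether carbon C13, which carries a two-carbon branch. This is the pattern left by a γ-alkoxyallyl-metal adding to an aldehyde, so the ring opens to an acyclic C12 aldehyde whose O7 carries a (Z)-3-borylprop-1-enyl group.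
3. Helpers: boron holds C15 and O12 in a six-membered chair fused to the forming eight-membered ring and is cleaved by water afterwards. The aldehyde stays masked as a diethyl acetal until closure, and the (Z)-C9=C10 alkene already in the chain brings the ends together. The vinyl group left on C13 is then hydrogenated to ethyl.
4. Forward order: C6–C7 by a glycolate aldol that carries the O7-allyl group from the start; C8–C9 by acetylide alkylation and semihydrogenation; lithiation–borylation of the allyl ether; ring closure (the only ring); then bromide and side chain.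
5. Stereochemistry: C6 and C7 from the (S)-benzyloxazolidinone syn-aldol; C13 from C7 (allylic strain in the bicyclic transition state); C12 from the (Z)-enol ether geometry (syn), then inverted by bromide; C3=C4 (E) from a stabilized Wittig reaction; C9=C10 (Z) from syn semihydrogenation.

Key step: step 9

Remark: atoms carry laurencin numbering (C1 alkyne terminus to C15 ethyl CH3; ring oxygen between C7 and C13). 2-(Allyloxy)acetic acid, 3-(tert-butyldimethylsilyloxy)propanal and 4,4-diethoxybut-1-yne are taken as catalogue compounds.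

**Route**

Step 1
Reactants: 1 (S)-4-benzyl-2-oxazolidinone; 2 2-(allyloxy)acetic acid
Product: 4 (S)-3-[2-(allyloxy)acetyl]-4-benzyloxazolidin-2-one, via mixed pivalic anhydride 3 (not isolated)
Conditions: 2, t-BuCOCl, Et3N, THF, −20 °C; then 1, LiCl, −20 °C → rt
Reagents that add atoms: none
Why: N-acylation of the oxazolidinone through the pivaloyl mixed anhydride (LiCl/Et3N protocol) should attack the less hindered glycolyl carbonyl; no stereocenter is touched.

Step 2
Reactants: 4 (S)-3-[2-(allyloxy)acetyl]-4-benzyloxazolidin-2-one; 5 3-(tert-butyldimethylsilyloxy)propanal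
Product: 8 (S)-3-[(2S,3R)-2-(allyloxy)-5-(tert-butyldimethylsilyloxy)-3-hydroxypentanoyl]-4-benzyloxazolidin-2-one, via boron enolate 6 (not isolated), via boron aldolate 7 (not isolated)
Conditions: n-Bu2BOTf, Et3N, CH2Cl2, −78 → 0 °C; then 5, −78 → 0 °C; then pH 7 buffer, MeOH, 30% H2O2, 0 °C
Reagents that add atoms: none
Why: Evans syn-aldol reaction: the (Z)-dibutylboron glycolate enolate should react through a Zimmerman–Traxler chair with the benzyl group shielding one enolate face, which sets C7 and C6 as the syn pair (2S,3R in the imide, 7R,6R in the target).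

Step 3
Reactants: 8 (S)-3-[(2S,3R)-2-(allyloxy)-5-(tert-butyldimethylsilyloxy)-3-hydroxypentanoyl]-4-benzyloxazolidin-2-one
Product: 9 (S)-3-[(2S,3R)-2-(allyloxy)-3,5-bis(tert-butyldimethylsilyloxy)pentanoyl]-4-benzyloxazolidin-2-one
Conditions: TBSOTf, 2,6-lutidine, CH2Cl2, 0 °C
Reagents that add atoms: tert-butyldimethylsilyl trifluoromethanesulfonate, CC(C)(C)[Si](C)(C)OS(=O)(=O)C(F)(F)F
Why: Silylation of the secondary alcohol with the silyl triflate and a hindered base is fast at 0 °C and should not cause retro-aldol cleavage; the O6 silyl ether must survive sec-BuLi later.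

Step 4
Reactants: 9 (S)-3-[(2S,3R)-2-(allyloxy)-3,5-bis(tert-butyldimethylsilyloxy)pentanoyl]-4-benzyloxazolidin-2-one
Product: 10 (2R,3R)-2-(allyloxy)-3,5-bis(tert-butyldimethylsilyloxy)pentan-1-ol
Conditions: LiBH4, MeOH (1 equiv), THF, 0 °C
Reagents that add atoms: none
Why: Reductive cleavage of the N-acyl oxazolidinone with LiBH4 should give the C8 primary alcohol without epimerizing C7 and returns the auxiliary.

Step 5
Reactants: 10 (2R,3R)-2-(allyloxy)-3,5-bis(tert-butyldimethylsilyloxy)pentan-1-ol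
Product: 11 (2R,3R)-2-(allyloxy)-3,5-bis(tert-butyldimethylsilyloxy)pentyl trifluoromethanesulfonate
Conditions: Tf2O, 2,6-lutidine, CH2Cl2, −78 °C; used at once
Reagents that add atoms: trifluoromethanesulfonic anhydride, O=S(=O)(OS(=O)(=O)C(F)(F)F)C(F)(F)F
Why: O-sulfonylation of the primary alcohol gives a β-alkoxy triflate, the leaving group that allows SN2 attack at this β-branched carbon at low temperature.

Step 6
Reactants: 11 (2R,3R)-2-(allyloxy)-3,5-bis(tert-butyldimethylsilyloxy)pentyl trifluoromethanesulfonate; 12 4,4-diethoxybut-1-yne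
Product: 14 (3R,4R)-4-(allyloxy)-1,3-bis(tert-butyldimethylsilyloxy)-9,9-diethoxynon-6-yne, via lithium acetylide 13 (not isolated)
Conditions: 12, n-BuLi, THF, −78 °C; then DMPU, 11, −78 → −20 °C
Reagents that add atoms: none
Why: SN2 alkylation of a lithium acetylide by a primary triflate should form C8–C9 and bring in C9–C12 with the aldehyde already masked as its diethyl acetal.

Step 7
Reactants: 14 (3R,4R)-4-(allyloxy)-1,3-bis(tert-butyldimethylsilyloxy)-9,9-diethoxynon-6-yne
Product: 15 (3R,4R,6Z)-4-(allyloxy)-1,3-bis(tert-butyldimethylsilyloxy)-9,9-diethoxynon-6-ene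
Conditions: H2 (1 atm), Pd/CaCO3 poisoned with Pb(OAc)2, quinoline, EtOAc, rt, stopped after 1 equiv of H2
Reagents that add atoms: none
Why: Lindlar semihydrogenation delivers both hydrogens to one face of the alkyne and so fixes the (Z)-C9=C10 alkene; the alkyne binds the poisoned surface far better than the terminal allyl alkene, which should survive.

Step 8
Reactants: 15 (3R,4R,6Z)-4-(allyloxy)-1,3-bis(tert-butyldimethylsilyloxy)-9,9-diethoxynon-6-ene
Product: 18 2-[(Z)-3-{[(3R,4R,6Z)-1,3-bis(tert-butyldimethylsilyloxy)-9,9-diethoxynon-6-en-4-yl]oxy}prop-2-enyl]-4,4,5,5-tetramethyl-1,3,2-dioxaborolane, via lithiated allyl ether 16 (not isolated), via lithium borate complex 17 (not isolated)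
Conditions: sec-BuLi, THF, −78 °C; then i-PrOBpin, −78 °C; then HCl (1 M in Et2O, 1 equiv), −78 °C → rt
Reagents that add atoms: 2-isopropoxy-4,4,5,5-tetramethyl-1,3,2-dioxaborolane, CC(C)OB1OC(C)(C)C(C)(C)O1
Why: Lithiation–borylation of an allyl ether: α-deprotonation gives the oxygen-chelated (Z)-alkoxyallyllithium, which boron electrophiles attack at the γ-terminus, so the (Z)-γ-alkoxyallylboronate should result; silyl ethers, acetal and the isolated alkene are inert at −78 °C.

Step 9
Reactants: 18 2-[(Z)-3-{[(3R,4R,6Z)-1,3-bis(tert-butyldimethylsilyloxy)-9,9-diethoxynon-6-en-4-yl]oxy}prop-2-enyl]-4,4,5,5-tetramethyl-1,3,2-dioxaborolane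
Product: 21 (2R,4Z,7R,8R)-2-[(1R)-1,3-bis(tert-butyldimethylsilyloxy)propyl]-8-vinyl-3,6,7,8-tetrahydro-2H-oxocin-7-ol, via C12 aldehyde 19 (not isolated), via O12 pinacol borate 20 (not isolated)
Conditions: LiBF4, MeCN/H2O (50:1), 0.005 M, rt; then pH 7 phosphate buffer
Reagents that add atoms: water, O
Why: Hydrolysis of the diethyl acetal under LiBF4 catalysis releases the C12 aldehyde 19, whose oxygen binds the boron held on C15 of the same chain, and the allyl unit is then transferred with allylic transposition through a six-membered chair (intramolecular allylboration), forming C12–C13 and the borate 20 that water cleaves to 21. The closest known reaction type is the syn-selective addition of (Z)-γ-alkoxyallylboronates to aldehydes and its intramolecular use for oxygen heterocycles. The oxocene closes in the 8-exo-trig mode (C13 attacks a carbonyl whose oxygen stays outside the ring), with the (Z)-C9=C10 alkene holding C8 and C11 on one side so that the chain ends meet. C12 is set by the (Z)-enol ether geometry: the ring oxygen is axial on C13 and the tether forces C11 equatorial on C12 in the chair, which gives the 12,13-syn pair, that is OH cis to vinyl on the ring (12R). C13 is set by C7: allylic 1,3-strain keeps H7 in the plane of the enol ether, so C6 and C8 sit on opposite faces and the aldehyde, which hangs from C8, can reach only one face of C13, the one that gives 13R and the 2,8-cis ring. The step needs intramolecular to beat intermolecular allylboration (high dilution) and cyclization to be faster than migration of the β,γ-alkene into conjugation, which the near-neutral medium and the pre-organized chain should secure.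

Step 10
Reactants: 21 (2R,4Z,7R,8R)-2-[(1R)-1,3-bis(tert-butyldimethylsilyloxy)propyl]-8-vinyl-3,6,7,8-tetrahydro-2H-oxocin-7-ol
Product: 22 (2R,4Z,7R,8R)-2-[(1R)-1,3-bis(tert-butyldimethylsilyloxy)propyl]-8-ethyl-3,6,7,8-tetrahydro-2H-oxocin-7-ol
Conditions: H2 (1 atm), RhCl(PPh3)3 (5 mol %), benzene/EtOH, rt, stopped after 1 equiv of H2
Reagents that add atoms: none
Why: Homogeneous hydrogenation with RhCl(PPh3)3 saturates a monosubstituted alkene in preference to a 1,2-disubstituted ring alkene (competitive binding), so the vinyl group should become the C14–C15 ethyl group while the (Z)-C9=C10 alkene is kept; no stereocenter is touched.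

Step 11
Reactants: 22 (2R,4Z,7R,8R)-2-[(1R)-1,3-bis(tert-butyldimethylsilyloxy)propyl]-8-ethyl-3,6,7,8-tetrahydro-2H-oxocin-7-ol
Product: 23 (2R,4Z,7S,8R)-7-bromo-2-[(1R)-1,3-bis(tert-butyldimethylsilyloxy)propyl]-8-ethyl-3,6,7,8-tetrahydro-2H-oxocine
Conditions: CBr4, P(n-C8H17)3, toluene, 70 °C
Reagents that add atoms: carbon tetrabromide, BrC(Br)(Br)Br
Why: Appel bromination (alkoxyphosphonium formation, then SN2 attack of bromide) should invert C12 from R to S and place Br trans to the ethyl group; the trialkylphosphine is chosen to limit elimination.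

Step 12
Reactants: 23 (2R,4Z,7S,8R)-7-bromo-2-[(1R)-1,3-bis(tert-butyldimethylsilyloxy)propyl]-8-ethyl-3,6,7,8-tetrahydro-2H-oxocine
Product: 24 (3R)-3-[(2R,4Z,7S,8R)-7-bromo-8-ethyl-3,6,7,8-tetrahydro-2H-oxocin-2-yl]-3-(tert-butyldimethylsilyloxy)propan-1-ol
Conditions: HF·pyridine, pyridine, THF, 0 °C
Reagents that add atoms: none
Why: Fluoride-mediated desilylation is much faster at the unhindered primary silyl ether than at the secondary O6 silyl ether next to the ring, so buffered HF·pyridine should free only O4.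

Step 13
Reactants: 24 (3R)-3-[(2R,4Z,7S,8R)-7-bromo-8-ethyl-3,6,7,8-tetrahydro-2H-oxocin-2-yl]-3-(tert-butyldimethylsilyloxy)propan-1-ol
Product: 25 (3R)-3-[(2R,4Z,7S,8R)-7-bromo-8-ethyl-3,6,7,8-tetrahydro-2H-oxocin-2-yl]-3-(tert-butyldimethylsilyloxy)propanal
Conditions: Dess–Martin periodinane, pyridine, CH2Cl2, 0 °C → rt
Reagents that add atoms: none
Why: Dess–Martin oxidation converts the primary alcohol to the C4 aldehyde under buffered, non-basic conditions that should leave the β-silyloxy group and the secondary bromide untouched.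

Step 14
Reactants: 25 (3R)-3-[(2R,4Z,7S,8R)-7-bromo-8-ethyl-3,6,7,8-tetrahydro-2H-oxocin-2-yl]-3-(tert-butyldimethylsilyloxy)propanal
Product: 26 (2E,5R)-5-[(2R,4Z,7S,8R)-7-bromo-8-ethyl-3,6,7,8-tetrahydro-2H-oxocin-2-yl]-5-(tert-butyldimethylsilyloxy)pent-2-enal
Conditions: Ph3P=CHCHO, toluene, 80 °C
Reagents that add atoms: (triphenylphosphoranylidene)acetaldehyde, O=CC=P(c1ccccc1)(c1ccccc1)c1ccccc1
Why: Wittig olefination with the stabilized formyl ylide is (E)-selective and should set the C3=C4 (E)-alkene while adding C2 and C3.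

Step 15
Reactants: 26 (2E,5R)-5-[(2R,4Z,7S,8R)-7-bromo-8-ethyl-3,6,7,8-tetrahydro-2H-oxocin-2-yl]-5-(tert-butyldimethylsilyloxy)pent-2-enal
Product: 27 tert-butyl{[(1R,3E)-1-[(2R,4Z,7S,8R)-7-bromo-8-ethyl-3,6,7,8-tetrahydro-2H-oxocin-2-yl]hex-3-en-5-ynyl]oxy}dimethylsilane
Conditions: Me3SiCHN2, LiN(i-Pr)2, THF, −78 °C; then 26, −78 → 0 °C; then H2O
Reagents that add atoms: (trimethylsilyl)diazomethane, C[Si](C)(C)C=[N+]=[N-]
Why: Colvin homologation: addition of lithiated Me3SiCHN2 to the aldehyde, Peterson elimination to the diazoalkene, loss of N2 and 1,2-hydrogen shift of the alkylidene carbene should give the terminal alkyne (C1) without touching the (E)-alkene or the bromide.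

Step 16
Reactants: 27 tert-butyl{[(1R,3E)-1-[(2R,4Z,7S,8R)-7-bromo-8-ethyl-3,6,7,8-tetrahydro-2H-oxocin-2-yl]hex-3-en-5-ynyl]oxy}dimethylsilane
Product: 28 (1R,3E)-1-[(2R,4Z,7S,8R)-7-bromo-8-ethyl-3,6,7,8-tetrahydro-2H-oxocin-2-yl]hex-3-en-5-yn-1-ol
Conditions: HF·pyridine, THF, 0 °C → rt
Reagents that add atoms: none
Why: Fluoride desilylation under non-basic conditions should free O6 without E2 loss of the secondary bromide or attack on the enyne.

Step 17
Reactants: 28 (1R,3E)-1-[(2R,4Z,7S,8R)-7-bromo-8-ethyl-3,6,7,8-tetrahydro-2H-oxocin-2-yl]hex-3-en-5-yn-1-ol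
Product: 29 (+)-laurencin, (1R,3E)-1-[(2R,4Z,7S,8R)-7-bromo-8-ethyl-3,6,7,8-tetrahydro-2H-oxocin-2-yl]hex-3-en-5-ynyl acetate
Conditions: Ac2O, pyridine, DMAP (cat.), CH2Cl2, rt
Reagents that add atoms: acetic anhydride, CC(=O)OC(C)=O
Why: DMAP-catalysed O-acylation of the secondary alcohol proceeds with retention at C6 and should give the target.

**Compound list**

1 | (S)-4-benzyl-2-oxazolidinone | O=C1N[C@@H](Cc2ccccc2)CO1 | starting material
2 | 2-(allyloxy)acetic acid | C=CCOCC(=O)O | starting material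
3 | 2-(allyloxy)acetic pivalic anhydride | C=CCOCC(=O)OC(=O)C(C)(C)C | intermediate
4 | (S)-3-[2-(allyloxy)acetyl]-4-benzyloxazolidin-2-one | C=CCOCC(=O)N1[C@@H](Cc2ccccc2)COC1=O | intermediate
5 | 3-(tert-butyldimethylsilyloxy)propanal | O=CCCO[Si](C)(C)C(C)(C)C | starting material
6 | (Z)-dibutylboron enolate of 4 | CCCCB(CCCC)O/C(=C\OCC=C)N1[C@@H](Cc2ccccc2)COC1=O | intermediate
7 | dibutylboron aldolate of 8 | CCCCB(CCCC)O[C@H](CCO[Si](C)(C)C(C)(C)C)[C@H](OCC=C)C(=O)N1[C@@H](Cc2ccccc2)COC1=O | intermediate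
8 | (S)-3-[(2S,3R)-2-(allyloxy)-5-(tert-butyldimethylsilyloxy)-3-hydroxypentanoyl]-4-benzyloxazolidin-2-one | O=C1OC[C@H](Cc2ccccc2)N1C(=O)[C@@H](OCC=C)[C@H](O)CCO[Si](C)(C)C(C)(C)C | intermediate
9 | (S)-3-[(2S,3R)-2-(allyloxy)-3,5-bis(tert-butyldimethylsilyloxy)pentanoyl]-4-benzyloxazolidin-2-one | O=C1OC[C@H](Cc2ccccc2)N1C(=O)[C@@H](OCC=C)[C@H](O[Si](C)(C)C(C)(C)C)CCO[Si](C)(C)C(C)(C)C | intermediate
10 | (2R,3R)-2-(allyloxy)-3,5-bis(tert-butyldimethylsilyloxy)pentan-1-ol | OC[C@@H](OCC=C)[C@H](O[Si](C)(C)C(C)(C)C)CCO[Si](C)(C)C(C)(C)C | intermediate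
11 | (2R,3R)-2-(allyloxy)-3,5-bis(tert-butyldimethylsilyloxy)pentyl trifluoromethanesulfonate | O=S(=O)(OC[C@@H](OCC=C)[C@H](O[Si](C)(C)C(C)(C)C)CCO[Si](C)(C)C(C)(C)C)C(F)(F)F | intermediate
12 | 4,4-diethoxybut-1-yne | C#CCC(OCC)OCC | starting material
13 | lithium 4,4-diethoxybut-1-yn-1-ide | [Li]C#CCC(OCC)OCC | intermediate
14 | (3R,4R)-4-(allyloxy)-1,3-bis(tert-butyldimethylsilyloxy)-9,9-diethoxynon-6-yne | CCOC(OCC)CC#CC[C@@H](OCC=C)[C@H](O[Si](C)(C)C(C)(C)C)CCO[Si](C)(C)C(C)(C)C | intermediate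
15 | (3R,4R,6Z)-4-(allyloxy)-1,3-bis(tert-butyldimethylsilyloxy)-9,9-diethoxynon-6-ene | CCOC(OCC)C/C=C\C[C@@H](OCC=C)[C@H](O[Si](C)(C)C(C)(C)C)CCO[Si](C)(C)C(C)(C)C | intermediate
16 | α-lithiated allyl ether of 15 | CCOC(OCC)C/C=C\C[C@@H](OC([Li])C=C)[C@H](O[Si](C)(C)C(C)(C)C)CCO[Si](C)(C)C(C)(C)C | intermediate
17 | lithium isopropoxy(pinacolato)[(Z)-3-alkoxyallyl]borate from 16 | CCOC(OCC)C/C=C\C[C@@H](O/C=C\C[B-]1(OC(C)C)OC(C)(C)C(C)(C)O1)[C@H](O[Si](C)(C)C(C)(C)C)CCO[Si](C)(C)C(C)(C)C.[Li+] | intermediate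
18 | 2-[(Z)-3-{[(3R,4R,6Z)-1,3-bis(tert-butyldimethylsilyloxy)-9,9-diethoxynon-6-en-4-yl]oxy}prop-2-enyl]-4,4,5,5-tetramethyl-1,3,2-dioxaborolane | CCOC(OCC)C/C=C\C[C@@H](O/C=C\CB1OC(C)(C)C(C)(C)O1)[C@H](O[Si](C)(C)C(C)(C)C)CCO[Si](C)(C)C(C)(C)C | intermediate
19 | (3Z,6R,7R)-7,9-bis(tert-butyldimethylsilyloxy)-6-{[(Z)-3-(4,4,5,5-tetramethyl-1,3,2-dioxaborolan-2-yl)prop-1-enyl]oxy}non-3-enal | O=CC/C=C\C[C@@H](O/C=C\CB1OC(C)(C)C(C)(C)O1)[C@H](O[Si](C)(C)C(C)(C)C)CCO[Si](C)(C)C(C)(C)C | intermediate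
20 | O12 pinacol borate of 21 | CC(C)(C)[Si](C)(C)OCC[C@@H](O[Si](C)(C)C(C)(C)C)[C@H]1C/C=C\C[C@@H](OB2OC(C)(C)C(C)(C)O2)[C@@H](C=C)O1 | intermediate
21 | (2R,4Z,7R,8R)-2-[(1R)-1,3-bis(tert-butyldimethylsilyloxy)propyl]-8-vinyl-3,6,7,8-tetrahydro-2H-oxocin-7-ol | CC(C)(C)[Si](C)(C)OCC[C@@H](O[Si](C)(C)C(C)(C)C)[C@H]1C/C=C\C[C@@H](O)[C@@H](C=C)O1 | intermediate
22 | (2R,4Z,7R,8R)-2-[(1R)-1,3-bis(tert-butyldimethylsilyloxy)propyl]-8-ethyl-3,6,7,8-tetrahydro-2H-oxocin-7-ol | CC(C)(C)[Si](C)(C)OCC[C@@H](O[Si](C)(C)C(C)(C)C)[C@H]1C/C=C\C[C@@H](O)[C@@H](CC)O1 | intermediate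
23 | (2R,4Z,7S,8R)-7-bromo-2-[(1R)-1,3-bis(tert-butyldimethylsilyloxy)propyl]-8-ethyl-3,6,7,8-tetrahydro-2H-oxocine | CC(C)(C)[Si](C)(C)OCC[C@@H](O[Si](C)(C)C(C)(C)C)[C@H]1C/C=C\C[C@H](Br)[C@@H](CC)O1 | intermediate
24 | (3R)-3-[(2R,4Z,7S,8R)-7-bromo-8-ethyl-3,6,7,8-tetrahydro-2H-oxocin-2-yl]-3-(tert-butyldimethylsilyloxy)propan-1-ol | OCC[C@@H](O[Si](C)(C)C(C)(C)C)[C@H]1C/C=C\C[C@H](Br)[C@@H](CC)O1 | intermediate
25 | (3R)-3-[(2R,4Z,7S,8R)-7-bromo-8-ethyl-3,6,7,8-tetrahydro-2H-oxocin-2-yl]-3-(tert-butyldimethylsilyloxy)propanal | O=CC[C@@H](O[Si](C)(C)C(C)(C)C)[C@H]1C/C=C\C[C@H](Br)[C@@H](CC)O1 | intermediate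
26 | (2E,5R)-5-[(2R,4Z,7S,8R)-7-bromo-8-ethyl-3,6,7,8-tetrahydro-2H-oxocin-2-yl]-5-(tert-butyldimethylsilyloxy)pent-2-enal | O=C/C=C/C[C@@H](O[Si](C)(C)C(C)(C)C)[C@H]1C/C=C\C[C@H](Br)[C@@H](CC)O1 | intermediate
27 | tert-butyl{[(1R,3E)-1-[(2R,4Z,7S,8R)-7-bromo-8-ethyl-3,6,7,8-tetrahydro-2H-oxocin-2-yl]hex-3-en-5-ynyl]oxy}dimethylsilane | C#C/C=C/C[C@@H](O[Si](C)(C)C(C)(C)C)[C@H]1C/C=C\C[C@H](Br)[C@@H](CC)O1 | intermediate
28 | (1R,3E)-1-[(2R,4Z,7S,8R)-7-bromo-8-ethyl-3,6,7,8-tetrahydro-2H-oxocin-2-yl]hex-3-en-5-yn-1-ol | C#C/C=C/C[C@@H](O)[C@H]1C/C=C\C[C@H](Br)[C@@H](CC)O1 | intermediate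
29 | (+)-laurencin, (1R,3E)-1-[(2R,4Z,7S,8R)-7-bromo-8-ethyl-3,6,7,8-tetrahydro-2H-oxocin-2-yl]hex-3-en-5-ynyl acetate | C#C/C=C/C[C@@H](OC(C)=O)[C@H]1C/C=C\C[C@H](Br)[C@@H](CC)O1 | target

**Count and risks**

Total step count: 17. Longest linear sequence: 17 steps (1 and 2 to 29; the route is fully linear).

Steps most likely to fail:

Step 9 (ring closure). What may go wrong: intermolecular allylboration leading to oligomers, migration of the β,γ-alkene of the freed aldehyde into conjugation, acid-promoted loss of the enol-ether boronate or of the primary silyl ether during unmasking, or poor facial selection at C13 relative to C7. The fallback sets out from 15 and returns at 21. It replaces the closed boron transition state by a Lewis-acid-promoted allylstannane–aldehyde cyclization with an open transition state, followed by correction of C12. Lithiation of 15 as in step 8 and trapping with Bu3SnCl should give the chromatographically stable (Z)-γ-alkoxyallyl tributylstannane F1. Acetal hydrolysis (LiBF4, wet MeCN) should give the stannyl aldehyde F2, which can be purified. BF3·OEt2 in CH2Cl2 at −78 °C under high dilution should close the ring, and this mode is expected to favour the 12,13-trans alcohol, the 12-epi alcohol F3. Mitsunobu inversion with 4-nitrobenzoic acid, PPh3 and diisopropyl azodicarboxylate should give the inverted 4-nitrobenzoate F4, and K2CO3 in MeOH then releases 21.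

Step 10 (vinyl to ethyl). What may go wrong: insufficient discrimination between the vinyl group and the ring (Z)-alkene, leading to over-reduction, or rhodium-hydride-induced double-bond migration. The fallback sets out from 21 and returns at 22. It replaces catalytic hydrogenation by stoichiometric hydrometalation and protonolysis. Cp2Zr(H)Cl (about 2.5 equiv, one of which is consumed by O12–H with loss of H2) in THF at rt adds to terminal alkenes far faster than to internal ones and should give the C15 alkylzirconocene chloride F5. Quenching with water replaces zirconium by hydrogen and frees O12, giving 22.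

Step 11 (bromide). What may go wrong: elimination to a diene, or participation of the ring oxygen across the ring (oxonium formation with ring contraction) in place of clean SN2 inversion at the phosphonium stage. The fallback sets out from 22 and returns at 23. It separates activation from displacement. ClCH2SO2Cl and pyridine in CH2Cl2 at 0 °C should give the chloromethanesulfonate F6, an isolable and very reactive sulfonate. LiBr in THF/DMPU at rt to 50 °C should then displace it with inversion to give 23.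

Further compounds
F1 | step 9 | (Z)-γ-alkoxyallyl tributylstannane from 15 | CCOC(OCC)C/C=C\C[C@@H](O/C=C\C[Sn](CCCC)(CCCC)CCCC)[C@H](O[Si](C)(C)C(C)(C)C)CCO[Si](C)(C)C(C)(C)C
F2 | step 9 | stannyl aldehyde, (3Z,6R,7R)-7,9-bis(tert-butyldimethylsilyloxy)-6-{[(Z)-3-(tributylstannyl)prop-1-enyl]oxy}non-3-enal | O=CC/C=C\C[C@@H](O/C=C\C[Sn](CCCC)(CCCC)CCCC)[C@H](O[Si](C)(C)C(C)(C)C)CCO[Si](C)(C)C(C)(C)C
F3 | step 9 | 12-epi alcohol, (2R,4Z,7S,8R)-2-[(1R)-1,3-bis(tert-butyldimethylsilyloxy)propyl]-8-vinyl-3,6,7,8-tetrahydro-2H-oxocin-7-ol | CC(C)(C)[Si](C)(C)OCC[C@@H](O[Si](C)(C)C(C)(C)C)[C@H]1C/C=C\C[C@H](O)[C@@H](C=C)O1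
F4 | step 9 | inverted 4-nitrobenzoate, (2R,4Z,7R,8R)-2-[(1R)-1,3-bis(tert-butyldimethylsilyloxy)propyl]-8-vinyl-3,6,7,8-tetrahydro-2H-oxocin-7-yl 4-nitrobenzoate | CC(C)(C)[Si](C)(C)OCC[C@@H](O[Si](C)(C)C(C)(C)C)[C@H]1C/C=C\C[C@@H](OC(=O)c2ccc(cc2)[N+](=O)[O-])[C@@H](C=C)O1
F5 | step 10 | C15 alkylzirconocene chloride of 21 (O12 also bound to zirconium) | CC(C)(C)[Si](C)(C)OCC[C@@H](O[Si](C)(C)C(C)(C)C)[C@H]1C/C=C\C[C@@H](O[Zr](Cl)(C2C=CC=C2)C2C=CC=C2)[C@@H](CC[Zr](Cl)(C2C=CC=C2)C2C=CC=C2)O1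
F6 | step 11 | chloromethanesulfonate of 22 | CC(C)(C)[Si](C)(C)OCC[C@@H](O[Si](C)(C)C(C)(C)C)[C@H]1C/C=C\C[C@@H](OS(=O)(=O)CCl)[C@@H](CC)O1
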